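## Analysis of the target

The target 32 is a monocyclic, elemane-type sesquiterpenoid. Its one cyclohexane ring (C5–C10) has a quaternary C10 (C14 methyl, C1=C2 vinyl), a single methylene C9, the acyloxy group on C8, the acrylic acid C11(=C13)–C12OOH on C7, a free hydroxyl on C6 and the unit C4(=C3)–C15H2OH on C5. Five ring stereocentres (5R,6S,7S,8S,10S) and the (2R) centre of the 3-hydroxy-2-methylpropanoyl residue must be controlled; C5–C8 are contiguous and C10 is an all-carbon quaternary neighbour of C5. In the chair that puts the C4 unit, the C11 unit, O8 and the vinyl group equatorial, the C14 methyl and the C6 hydroxyl are both axial and syn; O6 is therefore cis to the acrylic acid on C7 and trans to O8, and the C5 substituent is cis to C14. The sensitive groups are the γ-hydroxy-α-methylene acid (O6/C12), which can close to the cis-fused α-methylene lactone under acid, the acrylate as a Michael acceptor, the β-hydroxy ester side chain (epimerisation or elimination under base) and a primary allylic alcohol. The difficulty lies in the density of function: three hydroxyls of which only O8 is acylated, two carboxyl groups of which C12 must end free, an axial alcohol beside a quaternary centre, and three terminal alkenes that restrict oxidative and metathetic operations. The strategy rests on the C6 carbinol next to C7 carrying the 2-propenoate: this is the retron of a 2-(metallomethyl)acrylate adding through its γ-carbon to an aldehyde, and because C6–C7 is a ring bond the same addition, run intramolecularly, closes the ring and sets both centres cis.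

## Retrosynthetic reasoning

32 from 31. No skeletal bond is cut. All three protecting groups of 31 (two silyl ethers, one silylethyl ester) are chosen to fall to fluoride in one operation, which releases C12 as a carboxylate and so avoids acid at the stage where O6 could lactonise.

31 from 27 and 30. The acyl C–O bond at O8 is cut last. An ester on O8 earlier would be a leaving group in the 4-position of the allylmetal of the key step. The forward reaction has to distinguish the equatorial O8 of 27 from the axial O6, which is flanked by the C5 and C7 substituents and is syn to C14.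

27 from 24 (open form 25). The ring bond C6–C7 is cut. This is the only ring bond whose formation creates two stereocentres and delivers the acrylate at its final oxidation level. The precursor is a δ-hydroxy aldehyde and will exist as the six-membered lactol 24; this is used as a storage form that protects the epimerisable C5 next to the aldehyde. The forward reaction needs indium metal in water to open the lactol, form the allylmetal and close the ring with O6 cis to C11.

24 from 23, and 23 from 19 and 22. The C7=C11 double bond is cut by cross-metathesis. It is run on the ring acetal 19 and not on an open-chain vinyl carbinol, because the open chain holds the C7 and C1 vinyl groups as a 1,6-diene that would ring-close to a cyclopentene. In the six-membered acetal these two vinyl groups are trans and cannot meet.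

19 from 18 from 17. These are redox and protection steps. The δ-lactone 17 ties O8 to C6, so one hydride reduction gives the C6 aldehyde oxidation level and the free C8 oxygen together, with no separate protecting groups.

17 from 15. The C7–C8 bond is cut. A reagent-controlled vinyl addition to the C8 aldehyde sets C8, and the alkoxide closes onto the C6 ester. Any C8 epimer becomes a ring diastereomer that can be removed.

15 from 14 from 13 from 12. Functional group changes only: esterification of C6, release of O8 and oxidation to the aldehyde.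

12 from 10. The C5–C10 bond is cut by an ester enolate [3,3] rearrangement. It makes the quaternary centre and its tertiary neighbour in one step and leaves the C1=C2 vinyl group behind. The forward reaction needs an (E)-olefin in the allyl part, the E(O)-enolate, and a chiral boron substituent on the enolate oxygen for absolute control.

10 from 9 from 7 from 5 and 6. The ester C–O bond is cut. The anhydride 6 is opened by alcohol 5 at its non-conjugated carbonyl, and the remaining conjugated acid is reduced to C15 and silylated. The four-carbon acid part, with its 1,1-disubstituted olefin and the C15 oxygen, is thus taken directly from an itaconate.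

5 from 2 from 1. The trisubstituted olefin is made by methylmetalation of the alkyne and one-carbon capture, which gives only the (E)-isomer that the rearrangement requires.

22 from 20, and 30 from 29 from 28. These are the two side fragments: esterification of the bromo acid, and silylation then hydrolysis of the chiral-pool hydroxy ester.

## Alternatives that were turned down

Alternative 1: Radical cyclisation of a C6 bromoacetal with oxygen capture at C8.
- Disconnection: C7–C11 and C8–O.
- Key step: the bromoacetal A1 of a cyclohex-7-en-6-ol, with Bu3SnH under air, would give a primary radical that adds 5-exo to C7. The C8 radical would be trapped by O2 to give the cis-fused bicyclic acetal alcohol A2.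
- For: the cis relation of O6 and C11 is enforced by the five-membered ring fusion. This is a firmer guarantee than the transition-state preference the chosen route relies on. The carbocycle and C5/C10 could also be carried in from a cyclohexenol.
- Against: C11–C12 arrive as a saturated acetal. A2 would still need oxidation to the lactone, α-methylenation for C13, and then a regioselective opening of exactly the cis-fused lactone that the target avoids, with O8 acylated without relactonisation. The oxygenation at C8 must also win against tin hydride reduction of both radicals.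
- Comparison: at least six operations after the key step against two. The chosen route gives up the ring-fusion guarantee but delivers the acrylate open and at its final oxidation level.

Alternative 2: Ring-closing metathesis that selects one of two vinyl groups on C10.
- Disconnection: C8=C9.
- Key step: the acyclic bis-vinyl silyl enol ether A3, with second-generation Grubbs catalyst, would close to the cyclic enol ether A4 and make C10 stereogenic.
- For: six-membered ring-closing metathesis is robust, and C10 is created from a symmetric unit without any asymmetric C–C bond formation. On that point it is stronger than a rearrangement that must control enolate geometry. The C8 ketone is also revealed regiospecifically.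
- Against: the choice between the diastereotopic vinyl groups rests only on the C5 substituent. The 1,1-disubstituted silyl enol ether beside a quaternary carbon is a poor metathesis partner. The C5–C6–C7 triad must first be built in the open chain. After closure, a stereoselective C8 reduction is needed, and the CH2CH2O side chain must be converted into the acrylic acid by methylenation next to two β-oxygen substituents that can eliminate; this is about eight steps.
- Comparison: the chosen route sets C6 and C7 in the ring-closing step itself and needs two steps afterwards.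

Alternative 3: Intramolecular Stetter addition–elimination closing C7–C8.
- Disconnection: C7–C8.
- Key step: a triazolium-derived carbene would turn the C8 aldehyde of A5 into an acyl anion equivalent. This adds to C7 of the 2-(acetoxymethyl)enoate, and loss of acetate gives the ketone A6 with the C11=C13 acrylate in place.
- For: it is catalytic and metal-free, the acrylate appears directly, and the C7 configuration wanted (C11 equatorial) is the thermodynamic one. In atom economy it is at least as good as the chosen step.
- Against: in A6 the C7 hydrogen is α to the ketone and allylic to the acrylate, so epimerisation and migration of the double bond into conjugation threaten under the basic conditions. The O6 silyl ether is β to the ketone and can be eliminated. C6 must be set beforehand in the open chain. A C8 reduction to the equatorial alcohol must follow in the presence of the acrylate.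
- Comparison: the chosen route brings C8 in as an alcohol of defined configuration and forms C6 and C7 together in neutral water.

Key step: step 16

Assumption: the sense of induction of the two reagent-controlled steps follows the usual behaviour of these reagent classes — the (R,R)-diazaborolidine of step 6 is taken to give the (5R,10S) acid and (+)-MIB of step 10 the (8S) carbinol; if either sense is opposite, the mirror-image reagent is used.

## Steps

Step 1
Reactants: 1 but-3-yn-1-ol
Product: 2 1-[(but-3-yn-1-yloxy)methyl]-4-methoxybenzene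
Conditions: NaH, 4-methoxybenzyl chloride, Bu4NI (cat.), THF/DMF, 0 °C to rt
Reagents that add atoms: 4-methoxybenzyl chloride, COc1ccc(CCl)cc1
Why: Williamson etherification of the alkoxide; NaH does not deprotonate the alkyne C–H under these conditions, and the PMB ether can later be removed oxidatively beside silyl ethers.

Step 2
Reactants: 2 1-[(but-3-yn-1-yloxy)methyl]-4-methoxybenzene
Product: 5 (2E)-5-[(4-methoxybenzyl)oxy]-3-methylpent-2-en-1-ol, via alkenyldimethylalane 3 (not isolated), via lithium alkenylaluminate 4 (not isolated)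
Conditions: AlMe3, Cp2ZrCl2 (25 mol %), CH2Cl2, 0 °C to rt; n-BuLi, THF, −78 °C; (CH2O)n, −78 °C to rt; aq. potassium sodium tartrate
Reagents that add atoms: trimethylaluminium, C[Al](C)C; formaldehyde (as paraformaldehyde), C=O
Why: Zirconium-catalysed methylalumination (Negishi carboalumination) adds methyl and aluminium syn across the alkyne with aluminium on the terminal carbon, and the aluminate is hydroxymethylated with retention. The trisubstituted olefin should therefore form as the pure (E)-isomer, on which the C10 configuration depends.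

Step 3
Reactants: 5 (2E)-5-[(4-methoxybenzyl)oxy]-3-methylpent-2-en-1-ol; 6 itaconic anhydride (3-methylideneoxolane-2,5-dione)
Product: 7 4-{[(2E)-5-[(4-methoxybenzyl)oxy]-3-methylpent-2-en-1-yl]oxy}-2-methylidene-4-oxobutanoic acid
Conditions: toluene, 60 °C
Reagents that add atoms: none
Why: Uncatalysed alcoholysis of the anhydride takes place at the non-conjugated, more electrophilic carbonyl and should give the 4-ester with the acrylic acid free; no amine is used, so isomerisation to citraconic anhydride is avoided.

Step 4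
Reactants: 7 4-{[(2E)-5-[(4-methoxybenzyl)oxy]-3-methylpent-2-en-1-yl]oxy}-2-methylidene-4-oxobutanoic acid
Product: 9 (2E)-5-[(4-methoxybenzyl)oxy]-3-methylpent-2-en-1-yl 3-(hydroxymethyl)but-3-enoate, via mixed carbonic anhydride 8 (not isolated)
Conditions: i-BuOCOCl, N-methylmorpholine, THF, −15 °C; then NaBH4, THF/H2O, 0 °C
Reagents that add atoms: none
Why: Mixed-anhydride activation followed by borohydride reduces the carboxylic acid to the C15 alcohol beside the allyl ester and the trisubstituted olefin, which borane would attack; 1,2-reduction of the 2-substituted acryloyl unit is expected.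

Step 5
Reactants: 9 (2E)-5-[(4-methoxybenzyl)oxy]-3-methylpent-2-en-1-yl 3-(hydroxymethyl)but-3-enoate
Product: 10 (2E)-5-[(4-methoxybenzyl)oxy]-3-methylpent-2-en-1-yl 3-({[tert-butyl(dimethyl)silyl]oxy}methyl)but-3-enoate
Conditions: TBSCl, imidazole, CH2Cl2, 0 °C
Reagents that add atoms: tert-butyldimethylsilyl chloride, CC(C)(C)[Si](C)(C)Cl
Why: Standard silylation, carried out at once so that the γ-hydroxy ester cannot lactonise with loss of 5.

Step 6
Reactants: 10 (2E)-5-[(4-methoxybenzyl)oxy]-3-methylpent-2-en-1-yl 3-({[tert-butyl(dimethyl)silyl]oxy}methyl)but-3-enoate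
Product: 12 (2R,3S)-2-(3-{[tert-butyl(dimethyl)silyl]oxy}prop-1-en-2-yl)-3-ethenyl-5-[(4-methoxybenzyl)oxy]-3-methylpentanoic acid, via boron enolate 11 (not isolated)
Conditions: (4R,5R)-2-bromo-1,3-bis{[3,5-bis(trifluoromethyl)phenyl]sulfonyl}-4,5-diphenyl-1,3,2-diazaborolidine (1.2 equiv, made beforehand from the bis-sulfonamide and BBr3), Et3N, toluene/hexane, −78 °C, then 4 °C to rt; aqueous work-up
Reagents that add atoms: none
Why: Enantioselective Ireland–Claisen rearrangement of a chiral boron ester enolate, a reaction type established for 3-methylbut-3-enoates of (E)-3-methylalk-2-enols. In the chair transition state the E(O)-enolate (C4 unit trans to O–B) and the (E)-olefin give the required C5/C10 relative configuration, and the C2-symmetric bis-sulfonamide on boron shields one enolate face and so sets the absolute configuration.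

Step 7
Reactants: 12 (2R,3S)-2-(3-{[tert-butyl(dimethyl)silyl]oxy}prop-1-en-2-yl)-3-ethenyl-5-[(4-methoxybenzyl)oxy]-3-methylpentanoic acid
Product: 13 methyl (2R,3S)-2-(3-{[tert-butyl(dimethyl)silyl]oxy}prop-1-en-2-yl)-3-ethenyl-5-[(4-methoxybenzyl)oxy]-3-methylpentanoate
Conditions: Me3SiCHN2, toluene/MeOH, 0 °C
Reagents that add atoms: (trimethylsilyl)diazomethane, C[Si](C)(C)C=[N+]=[N-]
Why: Neutral O-methylation of the acid; no base is present that could epimerise C5 or move the C3=C4 double bond into conjugation.

Step 8
Reactants: 13 methyl (2R,3S)-2-(3-{[tert-butyl(dimethyl)silyl]oxy}prop-1-en-2-yl)-3-ethenyl-5-[(4-methoxybenzyl)oxy]-3-methylpentanoate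
Product: 14 methyl (2R,3S)-2-(3-{[tert-butyl(dimethyl)silyl]oxy}prop-1-en-2-yl)-3-ethenyl-5-hydroxy-3-methylpentanoate
Conditions: DDQ, CH2Cl2/pH 7 buffer, 0 °C
Reagents that add atoms: none
Why: Oxidative cleavage of the PMB ether through benzylic hydride abstraction; the TBS ether, the ester and the unactivated alkenes are inert, and the alcohol is used at once so that it does not close onto the ester.

Step 9
Reactants: 14 methyl (2R,3S)-2-(3-{[tert-butyl(dimethyl)silyl]oxy}prop-1-en-2-yl)-3-ethenyl-5-hydroxy-3-methylpentanoate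
Product: 15 methyl (2R,3S)-2-(3-{[tert-butyl(dimethyl)silyl]oxy}prop-1-en-2-yl)-3-ethenyl-3-methyl-5-oxopentanoate
Conditions: Dess–Martin periodinane, NaHCO3, CH2Cl2, 0 °C to rt
Reagents that add atoms: none
Why: Buffered Dess–Martin oxidation of the primary alcohol; the new aldehyde has no stereocentre at its α-carbon (C9H2 beside quaternary C10), so nothing can epimerise.

Step 10
Reactants: 15 methyl (2R,3S)-2-(3-{[tert-butyl(dimethyl)silyl]oxy}prop-1-en-2-yl)-3-ethenyl-3-methyl-5-oxopentanoate
Product: 17 (3R,4S,6S)-3-(3-{[tert-butyl(dimethyl)silyl]oxy}prop-1-en-2-yl)-4,6-diethenyl-4-methyloxan-2-one, via hydroxy ester 16 (not isolated)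
Conditions: (CH2=CH)2Zn, (+)-MIB [(+)-3-exo-morpholinoisoborneol] (10 mol %), toluene/hexane, −30 to 0 °C; aq. NH4Cl; then PPTS (cat.), toluene, 50 °C
Reagents that add atoms: divinylzinc, C=C[Zn]C=C
Why: Amino-alcohol-catalysed enantioselective addition of a vinylzinc reagent to an aldehyde; the (+)-ligand should direct the vinyl group to the Re face and give (8S), and the zinc reagent leaves the methyl ester alone. Acid-catalysed lactonisation then closes the δ-lactone, and any C8 epimer becomes a separable ring diastereomer.

Step 11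
Reactants: 17 (3R,4S,6S)-3-(3-{[tert-butyl(dimethyl)silyl]oxy}prop-1-en-2-yl)-4,6-diethenyl-4-methyloxan-2-one
Product: 18 (3R,4S,6S)-3-(3-{[tert-butyl(dimethyl)silyl]oxy}prop-1-en-2-yl)-4,6-diethenyl-4-methyloxan-2-ol (anomer mixture)
Conditions: i-Bu2AlH, CH2Cl2, −78 °C; aq. potassium sodium tartrate
Reagents that add atoms: none
Why: Reduction of a δ-lactone by i-Bu2AlH stops at the aluminium lactolate at low temperature; the lactol holds the C6 aldehyde oxidation level and O8 in one ring.

Step 12
Reactants: 18 (3R,4S,6S)-3-(3-{[tert-butyl(dimethyl)silyl]oxy}prop-1-en-2-yl)-4,6-diethenyl-4-methyloxan-2-ol (anomer mixture)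
Product: 19 {[(3R,4S,6S)-3-(3-{[tert-butyl(dimethyl)silyl]oxy}prop-1-en-2-yl)-4,6-diethenyl-4-methyloxan-2-yl]oxy}triethylsilane (anomer mixture)
Conditions: Et3SiCl, imidazole, CH2Cl2, 0 °C
Reagents that add atoms: chlorotriethylsilane, CC[Si](Cl)(CC)CC
Why: Silylation of the anomeric hydroxyl locks the ring form, so that no open-chain 1,6-diene (C7 and C1 vinyl groups) is present during the metathesis.

Step 13
Reactants: 20 2-(bromomethyl)prop-2-enoic acid
Product: 22 2-(trimethylsilyl)ethyl 2-(bromomethyl)prop-2-enoate, via acid chloride 21 (not isolated)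
Conditions: (COCl)2, DMF (cat.), CH2Cl2, 0 °C to rt; then Me3SiCH2CH2OH, 2,6-lutidine, CH2Cl2, 0 °C
Reagents that add atoms: 2-(trimethylsilyl)ethanol, C[Si](C)(C)CCO
Why: Acid chloride formation and esterification with a hindered, non-nucleophilic base that does not displace the allylic bromide; the silylethyl ester is chosen because fluoride removes it at the end.

Step 14
Reactants: 19 {[(3R,4S,6S)-3-(3-{[tert-butyl(dimethyl)silyl]oxy}prop-1-en-2-yl)-4,6-diethenyl-4-methyloxan-2-yl]oxy}triethylsilane; 22 2-(trimethylsilyl)ethyl 2-(bromomethyl)prop-2-enoate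
Product: 23 2-(trimethylsilyl)ethyl (2Z)-2-(bromomethyl)-3-[(2S,4S,5R)-5-(3-{[tert-butyl(dimethyl)silyl]oxy}prop-1-en-2-yl)-4-ethenyl-4-methyl-6-[(triethylsilyl)oxy]oxan-2-yl]prop-2-enoate
Conditions: second-generation Hoveyda–Grubbs catalyst RuCl2(H2IMes)(=CH-C6H4-2-O-i-Pr) (10 mol %), 22 (5 equiv), CH2Cl2, 40 °C
Reagents that add atoms: none
Why: Olefin cross-metathesis of a monosubstituted olefin with a 2-substituted acrylate used in excess, which should give the more stable trisubstituted enoate with C8 trans to the ester, (Z) by the priority of CH2Br. The C8 and C10 vinyl groups are trans on the acetal ring and cannot ring-close, and the neopentyl C1=C2 and the 1,1-disubstituted C3=C4 olefins are slow partners.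

Step 15
Reactants: 23 2-(trimethylsilyl)ethyl (2Z)-2-(bromomethyl)-3-[(2S,4S,5R)-5-(3-{[tert-butyl(dimethyl)silyl]oxy}prop-1-en-2-yl)-4-ethenyl-4-methyl-6-[(triethylsilyl)oxy]oxan-2-yl]prop-2-enoate
Product: 24 2-(trimethylsilyl)ethyl (2Z)-2-(bromomethyl)-3-[(2S,4S,5R)-5-(3-{[tert-butyl(dimethyl)silyl]oxy}prop-1-en-2-yl)-4-ethenyl-6-hydroxy-4-methyloxan-2-yl]prop-2-enoate (lactol, anomer mixture)
Conditions: AcOH/THF/H2O (3:1:1), 0 °C to rt
Reagents that add atoms: none
Why: Mild aqueous acid cleaves the anomeric triethylsilyl ether at silicon faster than the primary TBS ether and should give lactol 24, the ring tautomer of the δ-hydroxy aldehyde.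

Step 16
Reactants: 24 2-(trimethylsilyl)ethyl (2Z)-2-(bromomethyl)-3-[(2S,4S,5R)-5-(3-{[tert-butyl(dimethyl)silyl]oxy}prop-1-en-2-yl)-4-ethenyl-6-hydroxy-4-methyloxan-2-yl]prop-2-enoate
Product: 27 2-(trimethylsilyl)ethyl 2-[(1R,2S,3R,4S,6S)-3-(3-{[tert-butyl(dimethyl)silyl]oxy}prop-1-en-2-yl)-4-ethenyl-2,6-dihydroxy-4-methylcyclohexyl]prop-2-enoate, via open-chain hydroxy aldehyde 25 (not isolated), via allylindium dibromide 26 (not isolated)
Conditions: In powder (3 equiv), THF/H2O (1:1), 0.01 M, rt
Reagents that add atoms: none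
Why: In water the lactol 24 equilibrates with the δ-hydroxy aldehyde 25, as unprotected sugars do in indium allylations, and indium inserts into the allylic C13–Br bond to give the allylindium 26. This reacts at its γ-carbon C7 with the C6 carbonyl through a chair-like six-membered transition state in which indium bridges O6 and C13, forming C6–C7 and moving the double bond to C11=C13. The closest known reaction type is the intramolecular Barbier (and Reformatsky-type) cyclisation of formyl-tethered 2-(bromomethyl)acrylates to cis α-methylene-γ-hydroxy esters, together with aqueous indium allylation of lactols. The carbocycle closes in a 6-exo mode with respect to the carbonyl, whereas attack through C13 would need an eight-membered ring and is not expected. Because C8 is cis to C13 on the (Z)-olefin it is axial on the metallacycle, and the aldehyde substituent C5 must be equatorial to reach it; this is the syn mode of a (Z)-γ-substituted allylmetal and places O6 cis to C11 (O6 axial, C11 equatorial on the new ring). Of the two chairs of the forming carbocycle that allow this, the one with the C4 unit on C5, O8 and the C10 vinyl group equatorial is preferred over its ring-flipped counterpart with three axial groups, and it gives (6S,7R) in 27 at the single cost of a carbonyl oxygen axial and syn to C14. The free C8 hydroxyl is a poor leaving group, so 1,4-elimination to a diene is not invited; the TBS ether and the silylethyl ester are inert in neutral water, and dilution keeps the reaction intramolecular.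

Step 17
Reactants: 28 methyl (2R)-3-hydroxy-2-methylpropanoate
Product: 29 methyl (2R)-3-{[tert-butyl(dimethyl)silyl]oxy}-2-methylpropanoate
Conditions: TBSCl, imidazole, CH2Cl2, rt
Reagents that add atoms: tert-butyldimethylsilyl chloride, CC(C)(C)[Si](C)(C)Cl
Why: Standard silylation of the primary alcohol; the stereocentre is not touched.

Step 18
Reactants: 29 methyl (2R)-3-{[tert-butyl(dimethyl)silyl]oxy}-2-methylpropanoate
Product: 30 (2R)-3-{[tert-butyl(dimethyl)silyl]oxy}-2-methylpropanoic acid
Conditions: LiOH, THF/H2O, 0 °C; then dilute HCl to pH 4, 0 °C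
Reagents that add atoms: lithium hydroxide, [Li+].[OH-]
Why: Saponification at low temperature; once formed, the carboxylate is no longer acidic at the α-carbon, so the (R) centre should be kept.

Step 19
Reactants: 27 2-(trimethylsilyl)ethyl 2-[(1R,2S,3R,4S,6S)-3-(3-{[tert-butyl(dimethyl)silyl]oxy}prop-1-en-2-yl)-4-ethenyl-2,6-dihydroxy-4-methylcyclohexyl]prop-2-enoate; 30 (2R)-3-{[tert-butyl(dimethyl)silyl]oxy}-2-methylpropanoic acid
Product: 31 2-(trimethylsilyl)ethyl 2-[(1S,2S,3R,4S,6S)-3-(3-{[tert-butyl(dimethyl)silyl]oxy}prop-1-en-2-yl)-6-{[(2R)-3-{[tert-butyl(dimethyl)silyl]oxy}-2-methylpropanoyl]oxy}-4-ethenyl-2-hydroxy-4-methylcyclohexyl]prop-2-enoate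
Conditions: EDC·HCl, DMAP (0.2 equiv), CH2Cl2, 0 °C to rt
Reagents that add atoms: none
Why: Steglich-type esterification; the equatorial C8 hydroxyl should react well ahead of the axial C6 hydroxyl, which is flanked by the C5 and C7 substituents and syn to C14. Low temperature and substoichiometric DMAP limit epimerisation of the activated acyl group and lactonisation.

Step 20
Reactants: 31 2-(trimethylsilyl)ethyl 2-[(1S,2S,3R,4S,6S)-3-(3-{[tert-butyl(dimethyl)silyl]oxy}prop-1-en-2-yl)-6-{[(2R)-3-{[tert-butyl(dimethyl)silyl]oxy}-2-methylpropanoyl]oxy}-4-ethenyl-2-hydroxy-4-methylcyclohexyl]prop-2-enoate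
Product: 32 2-[(1S,2S,3R,4S,6S)-4-ethenyl-2-hydroxy-6-{[(2R)-3-hydroxy-2-methylpropanoyl]oxy}-3-(3-hydroxyprop-1-en-2-yl)-4-methylcyclohexyl]prop-2-enoic acid
Conditions: Bu4NF (6 equiv), THF, 0 °C to rt; then aq. NaH2PO4, 0 °C
Reagents that add atoms: none
Why: Fluoride cleaves both TBS ethers and fragments the 2-(trimethylsilyl)ethyl ester (loss of ethene and fluorosilane) to the carboxylate, which cannot lactonise; buffered acidification in the cold should then give the free acid.

## Compound list

1 | but-3-yn-1-ol | C#CCCO | starting material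
2 | 1-[(but-3-yn-1-yloxy)methyl]-4-methoxybenzene | C#CCCOCc1ccc(OC)cc1 | intermediate
3 | dimethyl{(1E)-4-[(4-methoxybenzyl)oxy]-2-methylbut-1-en-1-yl}alane | C[Al](C)/C=C(\C)CCOCc1ccc(OC)cc1 | intermediate
4 | lithium butyl(dimethyl){(1E)-4-[(4-methoxybenzyl)oxy]-2-methylbut-1-en-1-yl}aluminate | [Li+].CCCC[Al-](C)(C)/C=C(\C)CCOCc1ccc(OC)cc1 | intermediate
5 | (2E)-5-[(4-methoxybenzyl)oxy]-3-methylpent-2-en-1-ol | OC/C=C(\C)CCOCc1ccc(OC)cc1 | intermediate
6 | itaconic anhydride (3-methylideneoxolane-2,5-dione) | C=C1CC(=O)OC1=O | starting material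
7 | 4-{[(2E)-5-[(4-methoxybenzyl)oxy]-3-methylpent-2-en-1-yl]oxy}-2-methylidene-4-oxobutanoic acid | OC(=O)C(=C)CC(=O)OC/C=C(\C)CCOCc1ccc(OC)cc1 | intermediate
8 | mixed isobutyl carbonic anhydride of 7 | CC(C)COC(=O)OC(=O)C(=C)CC(=O)OC/C=C(\C)CCOCc1ccc(OC)cc1 | intermediate
9 | (2E)-5-[(4-methoxybenzyl)oxy]-3-methylpent-2-en-1-yl 3-(hydroxymethyl)but-3-enoate | OCC(=C)CC(=O)OC/C=C(\C)CCOCc1ccc(OC)cc1 | intermediate
10 | (2E)-5-[(4-methoxybenzyl)oxy]-3-methylpent-2-en-1-yl 3-({[tert-butyl(dimethyl)silyl]oxy}methyl)but-3-enoate | CC(C)(C)[Si](C)(C)OCC(=C)CC(=O)OC/C=C(\C)CCOCc1ccc(OC)cc1 | intermediate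
11 | E(O)-boron enolate of 10 on the (4R,5R)-1,3-bis{[3,5-bis(trifluoromethyl)phenyl]sulfonyl}-4,5-diphenyl-1,3,2-diazaborolidine | C=C(CO[Si](C)(C)C(C)(C)C)/C=C(/OB1N(S(=O)(=O)c2cc(cc(c2)C(F)(F)F)C(F)(F)F)[C@H](c2ccccc2)[C@@H](c2ccccc2)N1S(=O)(=O)c1cc(cc(c1)C(F)(F)F)C(F)(F)F)OC/C=C(\C)CCOCc1ccc(OC)cc1 | intermediate
12 | (2R,3S)-2-(3-{[tert-butyl(dimethyl)silyl]oxy}prop-1-en-2-yl)-3-ethenyl-5-[(4-methoxybenzyl)oxy]-3-methylpentanoic acid (5R,10S) | OC(=O)[C@@H](C(=C)CO[Si](C)(C)C(C)(C)C)[C@](C)(C=C)CCOCc1ccc(OC)cc1 | intermediate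
13 | methyl ester of 12 | COC(=O)[C@@H](C(=C)CO[Si](C)(C)C(C)(C)C)[C@](C)(C=C)CCOCc1ccc(OC)cc1 | intermediate
14 | methyl (2R,3S)-2-(3-{[tert-butyl(dimethyl)silyl]oxy}prop-1-en-2-yl)-3-ethenyl-5-hydroxy-3-methylpentanoate | COC(=O)[C@@H](C(=C)CO[Si](C)(C)C(C)(C)C)[C@](C)(C=C)CCO | intermediate
15 | methyl (2R,3S)-2-(3-{[tert-butyl(dimethyl)silyl]oxy}prop-1-en-2-yl)-3-ethenyl-3-methyl-5-oxopentanoate | COC(=O)[C@@H](C(=C)CO[Si](C)(C)C(C)(C)C)[C@](C)(C=C)CC=O | intermediate
16 | methyl (2R,3S,5S)-2-(3-{[tert-butyl(dimethyl)silyl]oxy}prop-1-en-2-yl)-3-ethenyl-5-hydroxy-3-methylhept-6-enoate | COC(=O)[C@@H](C(=C)CO[Si](C)(C)C(C)(C)C)[C@](C)(C=C)C[C@H](O)C=C | intermediate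
17 | (3R,4S,6S)-3-(3-{[tert-butyl(dimethyl)silyl]oxy}prop-1-en-2-yl)-4,6-diethenyl-4-methyloxan-2-one (5R,8S,10S) | O=C1O[C@H](C=C)C[C@@](C)(C=C)[C@@H]1C(=C)CO[Si](C)(C)C(C)(C)C | intermediate
18 | (3R,4S,6S)-3-(3-{[tert-butyl(dimethyl)silyl]oxy}prop-1-en-2-yl)-4,6-diethenyl-4-methyloxan-2-ol, anomer mixture | OC1O[C@H](C=C)C[C@@](C)(C=C)[C@@H]1C(=C)CO[Si](C)(C)C(C)(C)C | intermediate
19 | triethylsilyl ether of lactol 18, anomer mixture | CC[Si](CC)(CC)OC1O[C@H](C=C)C[C@@](C)(C=C)[C@@H]1C(=C)CO[Si](C)(C)C(C)(C)C | intermediate
20 | 2-(bromomethyl)prop-2-enoic acid | C=C(CBr)C(=O)O | starting material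
21 | 2-(bromomethyl)prop-2-enoyl chloride | C=C(CBr)C(=O)Cl | intermediate
22 | 2-(trimethylsilyl)ethyl 2-(bromomethyl)prop-2-enoate | C=C(CBr)C(=O)OCC[Si](C)(C)C | intermediate
23 | 2-(trimethylsilyl)ethyl (2Z)-2-(bromomethyl)-3-[(2S,4S,5R)-5-(3-{[tert-butyl(dimethyl)silyl]oxy}prop-1-en-2-yl)-4-ethenyl-4-methyl-6-[(triethylsilyl)oxy]oxan-2-yl]prop-2-enoate | CC[Si](CC)(CC)OC1O[C@H](/C=C(\CBr)C(=O)OCC[Si](C)(C)C)C[C@@](C)(C=C)[C@@H]1C(=C)CO[Si](C)(C)C(C)(C)C | intermediate
24 | lactol of the key-step precursor: 2-(trimethylsilyl)ethyl (2Z)-2-(bromomethyl)-3-[(2S,4S,5R)-5-(3-{[tert-butyl(dimethyl)silyl]oxy}prop-1-en-2-yl)-4-ethenyl-6-hydroxy-4-methyloxan-2-yl]prop-2-enoate | OC1O[C@H](/C=C(\CBr)C(=O)OCC[Si](C)(C)C)C[C@@](C)(C=C)[C@@H]1C(=C)CO[Si](C)(C)C(C)(C)C | intermediate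
25 | open-chain tautomer of 24: 2-(trimethylsilyl)ethyl (2Z,4S,6S,7R)-2-(bromomethyl)-9-{[tert-butyl(dimethyl)silyl]oxy}-6-ethenyl-7-formyl-4-hydroxy-6-methyl-8-methylidenenon-2-enoate | O=C[C@@H](C(=C)CO[Si](C)(C)C(C)(C)C)[C@](C)(C=C)C[C@H](O)/C=C(\CBr)C(=O)OCC[Si](C)(C)C | intermediate
26 | allylindium dibromide derived from 25 (C13–InBr2) | O=C[C@@H](C(=C)CO[Si](C)(C)C(C)(C)C)[C@](C)(C=C)C[C@H](O)/C=C(\C[In](Br)Br)C(=O)OCC[Si](C)(C)C | intermediate
27 | 2-(trimethylsilyl)ethyl 2-[(1R,2S,3R,4S,6S)-3-(3-{[tert-butyl(dimethyl)silyl]oxy}prop-1-en-2-yl)-4-ethenyl-2,6-dihydroxy-4-methylcyclohexyl]prop-2-enoate (5R,6S,7R,8S,10S) | C=C[C@]1(C)C[C@H](O)[C@@H](C(=C)C(=O)OCC[Si](C)(C)C)[C@@H](O)[C@H]1C(=C)CO[Si](C)(C)C(C)(C)C | intermediate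
28 | methyl (2R)-3-hydroxy-2-methylpropanoate | COC(=O)[C@H](C)CO | starting material
29 | methyl (2R)-3-{[tert-butyl(dimethyl)silyl]oxy}-2-methylpropanoate | COC(=O)[C@H](C)CO[Si](C)(C)C(C)(C)C | intermediate
30 | (2R)-3-{[tert-butyl(dimethyl)silyl]oxy}-2-methylpropanoic acid | OC(=O)[C@H](C)CO[Si](C)(C)C(C)(C)C | intermediate
31 | 2-(trimethylsilyl)ethyl 2-[(1S,2S,3R,4S,6S)-3-(3-{[tert-butyl(dimethyl)silyl]oxy}prop-1-en-2-yl)-6-{[(2R)-3-{[tert-butyl(dimethyl)silyl]oxy}-2-methylpropanoyl]oxy}-4-ethenyl-2-hydroxy-4-methylcyclohexyl]prop-2-enoate | C=C[C@]1(C)C[C@H](OC(=O)[C@H](C)CO[Si](C)(C)C(C)(C)C)[C@@H](C(=C)C(=O)OCC[Si](C)(C)C)[C@@H](O)[C@H]1C(=C)CO[Si](C)(C)C(C)(C)C | intermediate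
32 | 2-[(1S,2S,3R,4S,6S)-4-ethenyl-2-hydroxy-6-{[(2R)-3-hydroxy-2-methylpropanoyl]oxy}-3-(3-hydroxyprop-1-en-2-yl)-4-methylcyclohexyl]prop-2-enoic acid (5R,6S,7S,8S,10S) | C=C[C@]1(C)C[C@H](OC(=O)[C@H](C)CO)[C@@H](C(=C)C(=O)O)[C@@H](O)[C@H]1C(=C)CO | target

## Step count and least certain steps

Total: 20 steps. Longest linear sequence: 17 steps (steps 1–12, 14–16, 19, 20). Steps 13, 17 and 18 prepare the two side fragments.

Step 16 (key step). The main risks are slow opening of the lactol compared with protonolysis of the allylindium (loss of the bromide as a reduced olefin), imperfect choice between the two chair transition states (a C6/C7 diastereomer), and closure of the new C6 alkoxide onto the silylethyl ester to a lactone. Fallback: leave the route at 23 and convert the bromide into a storable allylboron reagent. Borylation with bis(pinacolato)diboron and the zerovalent palladium catalyst Pd2(dba)3 in toluene at 50 °C should give the 2-(alkoxycarbonyl)allylboronate F1, with C8 still cis to C13. Aqueous acetic acid frees the lactol F2. Warming in toluene, if needed with Sc(OTf)3 as catalyst, lets the open-chain aldehyde undergo intramolecular allylboration through the same closed chair to the borate ester F3, whose hydrolysis on work-up rejoins the route at 27. The boronate is stable to water and cannot eliminate, so it can wait for the lactol to open.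

Step 14 (cross-metathesis). The hindered, electron-poor 1,1-disubstituted partner may turn over slowly with the oxygen-substituted vinyl group, which would lead to homodimerisation of 19, erosion of the olefin geometry or catalyst decay. Fallback: build the olefin by a Morita–Baylis–Hillman reaction and allylic transposition, setting out from aldehyde 15. Addition of 2-lithio-1,3-dithiane (THF, −78 °C) and lactonisation gives the dithianyl lactone F4 and its C8 epimer F5, which are separated by chromatography. Reduction with i-Bu2AlH and silylation with Et3SiCl convert F4 into the lactol F6 and its triethylsilyl ether F7. MeI/CaCO3 in aqueous MeCN frees the C7 aldehyde F8. Reaction with 2-(trimethylsilyl)ethyl acrylate and DABCO gives the allylic alcohol F9, and N-bromosuccinimide/Me2S converts it with transposition into the (Z)-bromide, rejoining the route at 23.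

Step 6 (boron-mediated rearrangement). Enolisation may not give the E(O)-enolate cleanly (loss of C5/C10 diastereoselectivity), the facial control may be incomplete, and the boron Lewis acid may attack the PMB or TBS ether. Fallback: from ester 10, LDA in THF at −78 °C and then Me3SiCl/Et3N give the (E)-trimethylsilyl ketene acetal F10, which rearranges on warming to the racemic trimethylsilyl ester F11. Aqueous work-up gives acid 12 together with its enantiomer F12, which is removed by chromatography on a chiral stationary phase (or by crystallisation with a chiral amine). The route is rejoined at 12.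

Step 10 (vinyl addition). Facial selection may be incomplete for an α-unbranched aldehyde with a β-quaternary centre, and vinyl transfer from zinc may be sluggish. Fallback: from aldehyde 15, vinylmagnesium bromide (THF, −78 °C) gives 16 together with its C8 epimer F13. Lactonisation gives 17 and the epimeric lactone F14, which are separable as ring diastereomers. F14 is saponified (LiOH) to the hydroxy acid F15 and relactonised under Mitsunobu conditions (PPh3, diisopropyl azodicarboxylate) with inversion at C8, so that both epimers end as 17.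

Step 4 (acid reduction). Conjugate reduction of the acryloyl mixed anhydride may compete, and the γ-hydroxy ester 9 may lactonise with expulsion of 5. Fallback: make the acid part separately and esterify, setting out from alcohol 5 and rejoining at 10. 2-Methylidenepropane-1,3-diol F16 is monosilylated (NaH, TBSCl) to F17 and converted into the methyl carbonate F18 (ClCO2Me, pyridine). Decarboxylative carbonylation (Pd(OAc)2, PPh3, CO, MeOH) gives the β,γ-unsaturated methyl ester F19, which is saponified to the acid F20 and coupled with 5 (EDC, catalytic DMAP) to give 10.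

## Further compounds

F1 | step 16 | allylboronate of 23: 2-(trimethylsilyl)ethyl 2-[(4,4,5,5-tetramethyl-1,3,2-dioxaborolan-2-yl)methyl]-3-[(2S,4S,5R)-5-(3-{[tert-butyl(dimethyl)silyl]oxy}prop-1-en-2-yl)-4-ethenyl-4-methyl-6-[(triethylsilyl)oxy]oxan-2-yl]prop-2-enoate (C8 cis to C13) | CC[Si](CC)(CC)OC1O[C@H](/C=C(\CB2OC(C)(C)C(C)(C)O2)C(=O)OCC[Si](C)(C)C)C[C@@](C)(C=C)[C@@H]1C(=C)CO[Si](C)(C)C(C)(C)C
F2 | step 16 | lactol of F1 | OC1O[C@H](/C=C(\CB2OC(C)(C)C(C)(C)O2)C(=O)OCC[Si](C)(C)C)C[C@@](C)(C=C)[C@@H]1C(=C)CO[Si](C)(C)C(C)(C)C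
F3 | step 16 | O6-pinacol borate ester of 27 | C=C[C@]1(C)C[C@H](O)[C@@H](C(=C)C(=O)OCC[Si](C)(C)C)[C@@H](OB2OC(C)(C)C(C)(C)O2)[C@H]1C(=C)CO[Si](C)(C)C(C)(C)C
F4 | step 14 | (3R,4S,6S)-3-(3-{[tert-butyl(dimethyl)silyl]oxy}prop-1-en-2-yl)-6-(1,3-dithian-2-yl)-4-ethenyl-4-methyloxan-2-one | O=C1O[C@H](C2SCCCS2)C[C@@](C)(C=C)[C@@H]1C(=C)CO[Si](C)(C)C(C)(C)C
F5 | step 14 | C8 epimer of F4 (6R) | O=C1O[C@@H](C2SCCCS2)C[C@@](C)(C=C)[C@@H]1C(=C)CO[Si](C)(C)C(C)(C)C
F6 | step 14 | lactol from F4, anomer mixture | OC1O[C@H](C2SCCCS2)C[C@@](C)(C=C)[C@@H]1C(=C)CO[Si](C)(C)C(C)(C)C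
F7 | step 14 | triethylsilyl ether of F6 | CC[Si](CC)(CC)OC1O[C@H](C2SCCCS2)C[C@@](C)(C=C)[C@@H]1C(=C)CO[Si](C)(C)C(C)(C)C
F8 | step 14 | C7 aldehyde: (2S,4S,5R)-5-(3-{[tert-butyl(dimethyl)silyl]oxy}prop-1-en-2-yl)-4-ethenyl-4-methyl-6-[(triethylsilyl)oxy]oxane-2-carbaldehyde | CC[Si](CC)(CC)OC1O[C@H](C=O)C[C@@](C)(C=C)[C@@H]1C(=C)CO[Si](C)(C)C(C)(C)C
F9 | step 14 | Morita–Baylis–Hillman adduct of F8 with 2-(trimethylsilyl)ethyl acrylate (C7 carbinol epimers) | CC[Si](CC)(CC)OC1O[C@H](C(O)C(=C)C(=O)OCC[Si](C)(C)C)C[C@@](C)(C=C)[C@@H]1C(=C)CO[Si](C)(C)C(C)(C)C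
F10 | step 6 | (E)-trimethylsilyl ketene acetal of 10 | C=C(CO[Si](C)(C)C(C)(C)C)/C=C(/O[Si](C)(C)C)OC/C=C(\C)CCOCc1ccc(OC)cc1
F11 | step 6 | trimethylsilyl ester of the rearranged acid, racemic (one enantiomer drawn) | C[Si](C)(C)OC(=O)[C@@H](C(=C)CO[Si](C)(C)C(C)(C)C)[C@](C)(C=C)CCOCc1ccc(OC)cc1
F12 | step 6 | enantiomer of 12, (2S,3R) | OC(=O)[C@H](C(=C)CO[Si](C)(C)C(C)(C)C)[C@@](C)(C=C)CCOCc1ccc(OC)cc1
F13 | step 10 | C8 epimer of 16, (2R,3S,5R) | COC(=O)[C@@H](C(=C)CO[Si](C)(C)C(C)(C)C)[C@](C)(C=C)C[C@@H](O)C=C
F14 | step 10 | C8 epimer of 17, (3R,4S,6R) | O=C1O[C@@H](C=C)C[C@@](C)(C=C)[C@@H]1C(=C)CO[Si](C)(C)C(C)(C)C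
F15 | step 10 | (2R,3S,5R)-2-(3-{[tert-butyl(dimethyl)silyl]oxy}prop-1-en-2-yl)-3-ethenyl-5-hydroxy-3-methylhept-6-enoic acid | OC(=O)[C@@H](C(=C)CO[Si](C)(C)C(C)(C)C)[C@](C)(C=C)C[C@@H](O)C=C
F16 | step 4 | 2-methylidenepropane-1,3-diol | C=C(CO)CO
F17 | step 4 | 2-({[tert-butyl(dimethyl)silyl]oxy}methyl)prop-2-en-1-ol | C=C(CO)CO[Si](C)(C)C(C)(C)C
F18 | step 4 | 2-({[tert-butyl(dimethyl)silyl]oxy}methyl)prop-2-en-1-yl methyl carbonate | C=C(COC(=O)OC)CO[Si](C)(C)C(C)(C)C
F19 | step 4 | methyl 3-({[tert-butyl(dimethyl)silyl]oxy}methyl)but-3-enoate | COC(=O)CC(=C)CO[Si](C)(C)C(C)(C)C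
F20 | step 4 | 3-({[tert-butyl(dimethyl)silyl]oxy}methyl)but-3-enoic acid | OC(=O)CC(=C)CO[Si](C)(C)C(C)(C)C
A1 | alternative 1 | C6 bromoacetal of the cyclohex-7-en-6-ol | C=C[C@]1(C)CC=C[C@@H](OC(CBr)OCC)[C@H]1C(=C)CO[Si](C)(C)C(C)(C)C
A2 | alternative 1 | C8 alcohol of the cis-fused bicyclic ethyl acetal (acetal epimers) | C=C[C@]1(C)C[C@H](O)[C@H]2CC(OCC)O[C@H]2[C@H]1C(=C)CO[Si](C)(C)C(C)(C)C
A3 | alternative 2 | acyclic bis-vinyl C8 silyl enol ether | C=CC(C)(C=C)[C@H](C(=C)CO[Si](C)(C)C(C)(C)C)[C@H](O[Si](C)(C)C(C)(C)C)[C@H](CCOCc1ccc(OC)cc1)C(=C)O[Si](C)(C)C(C)(C)C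
A4 | alternative 2 | cyclic C8 silyl enol ether | C=C[C@]1(C)C=C(O[Si](C)(C)C(C)(C)C)[C@@H](CCOCc2ccc(OC)cc2)[C@@H](O[Si](C)(C)C(C)(C)C)[C@H]1C(=C)CO[Si](C)(C)C(C)(C)C
A5 | alternative 3 | C8 aldehyde with tethered 2-(acetoxymethyl)enoate | O=CC[C@@](C)(C=C)[C@H](C(=C)CO[Si](C)(C)C(C)(C)C)[C@H](O[Si](C)(C)C(C)(C)C)/C=C(\COC(C)=O)C(=O)OCC[Si](C)(C)C
A6 | alternative 3 | C8 ketone with the C7 acrylate in place | C=C[C@]1(C)CC(=O)[C@@H](C(=C)C(=O)OCC[Si](C)(C)C)[C@@H](O[Si](C)(C)C(C)(C)C)[C@H]1C(=C)CO[Si](C)(C)C(C)(C)C
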